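**Retrosynthetic overview**

1. Locants: C1H=C2(CH3)–C3H(OAc)–C4H2–C4a–C5H(CH3)–C6H(OAc)–C7H2–C8[=C9(CH3)C10H2OCHO]–C8a; ring A = C1–C4, C4a, C8a; ring B = C4a–C8a; α is the face of H-4a and H-8a, β the other face. The target is (3R,4aS,5R,6R,8aS,8E), i.e. 3β-OAc, 5α-CH3, 6β-OAc.
2. Feature: the C1H=C2(CH3)–C3H(O) allylic unit of ring A is what remains when one carbon (C2) is inserted between the two alkene carbons (C1, C3) of a cis-fused cyclopentene. Ring A is therefore made last, by CBr2 insertion into a cis-hydrindene, silver-assisted opening and water capture at C3; C2–Br then becomes C2–CH3 (Negishi) and C3 is reset by oxidation and Luche reduction.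
3. End game: formate ⇐ C10 alcohol ⇐ 1,3-transposition of a C8 isopropenyl carbinol ⇐ C8 ketone (dioxolane); 6β-OAc ⇐ Mitsunobu inversion of a 6α-alcohol.
4. cis-Hydrindene ⇐ TiCl4-promoted [3+2] annulation of trimethylsilylallene onto (4R,5S)-4-methyl-5-silyloxycyclohexenone; enone ⇐ ring-closing metathesis; C5/C6 ⇐ Brown (E)-crotylboration.
5. Order of ring formation: ring B (metathesis), then the five-membered ring (annulation), then ring A (one-carbon expansion of the five-membered ring).

Key step: step 11

Remark on the chemistry: in additions to the β-carbon of cyclohexenones a 5-oxygen substituent directs the nucleophile to its opposite face more strongly than a 4-methyl group does, so a trans-4-methyl-5-silyloxy enone would be annulated mainly on the wrong face of C4a; the enone is therefore built with methyl and silyloxy cis (both then direct to the same face), the ring expansion is run on the 6α-silyloxy hydrindene, and C6 is inverted in the step that installs its acetate; the C6 ether is TBDPS so that it survives the acid that removes the vinylsilane.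

**Route**

Step 1
Reactants: 1 3-[(tert-butyldimethylsilyl)oxy]propanal; 2 (E)-but-2-ene
Product: 4 (3S,4R)-1-[(tert-butyldimethylsilyl)oxy]-4-methylhex-5-en-3-ol, via (E)-crotyldiisopinocampheylborane 3 (not isolated)
Conditions: 2, KOtBu, n-BuLi, THF, −78 to −45 °C; (+)-Ipc2BOMe [from (−)-α-pinene], −78 °C; BF3·OEt2; 1, −78 °C; then NaOH, H2O2, 0 °C to rt
Reagents that add atoms: none
Why: Brown crotylboration through a chair Zimmerman–Traxler transition state, in which the E-crotyl geometry gives the 3,4-anti pair and the isopinocampheyl groups select the aldehyde face that gives 3S (hence 4R); these centres become C6 and C5.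

Step 2
Reactants: 4 (3S,4R)-1-[(tert-butyldimethylsilyl)oxy]-4-methylhex-5-en-3-ol
Product: 5 (3S,4R)-3-[(tert-butyldiphenylsilyl)oxy]-1-[(tert-butyldimethylsilyl)oxy]-4-methylhex-5-ene
Conditions: TBDPSCl, imidazole, DMAP (cat.), DMF, 45 °C
Reagents that add atoms: tert-butyl(chloro)diphenylsilane, CC(C)(C)[Si](Cl)(c1ccccc1)c1ccccc1
Why: Imidazole-promoted silylation of the secondary alcohol gives an ether that is stable to the Lewis and Brønsted acids used in steps 3, 8 and 9.

Step 3
Reactants: 5 (3S,4R)-3-[(tert-butyldiphenylsilyl)oxy]-1-[(tert-butyldimethylsilyl)oxy]-4-methylhex-5-ene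
Product: 6 (3S,4R)-3-[(tert-butyldiphenylsilyl)oxy]-4-methylhex-5-en-1-ol
Conditions: CSA (cat.), MeOH/CH2Cl2 (1:1), 0 °C
Reagents that add atoms: none
Why: Acid-catalysed methanolysis removes the unhindered primary TBS ether far faster than the hindered secondary TBDPS ether.

Step 4
Reactants: 6 (3S,4R)-3-[(tert-butyldiphenylsilyl)oxy]-4-methylhex-5-en-1-ol
Product: 7 (3S,4R)-3-[(tert-butyldiphenylsilyl)oxy]-4-methylhex-5-enal
Conditions: Dess–Martin periodinane, NaHCO3, CH2Cl2, 0 °C to rt
Reagents that add atoms: none
Why: Dess–Martin oxidation under buffered, non-basic conditions gives the aldehyde without loss of the silyloxy group by elimination.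

Step 5
Reactants: 7 (3S,4R)-3-[(tert-butyldiphenylsilyl)oxy]-4-methylhex-5-enal
Product: 8 (5S,6R)-5-[(tert-butyldiphenylsilyl)oxy]-6-methylocta-1,7-dien-3-ol (both C3 epimers)
Conditions: CH2=CHMgBr, THF, −78 °C
Reagents that add atoms: vinylmagnesium bromide, C=C[Mg]Br
Why: Grignard 1,2-addition supplies the second terminal alkene; the new carbinol centre is not controlled and is removed by oxidation in step 7.

Step 6
Reactants: 8 (5S,6R)-5-[(tert-butyldiphenylsilyl)oxy]-6-methylocta-1,7-dien-3-ol
Product: 9 (4R,5S)-5-[(tert-butyldiphenylsilyl)oxy]-4-methylcyclohex-2-en-1-ol (both C1 epimers)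
Conditions: second-generation Grubbs catalyst RuCl2(=CHPh)(H2IMes)(PCy3) (3 mol%), CH2Cl2, 40 °C
Reagents that add atoms: none
Why: Ring-closing metathesis of the 1,7-diene closes ring B as a cyclohexene and is driven by loss of ethene.

Step 7
Reactants: 9 (4R,5S)-5-[(tert-butyldiphenylsilyl)oxy]-4-methylcyclohex-2-en-1-ol
Product: 10 (4R,5S)-5-[(tert-butyldiphenylsilyl)oxy]-4-methylcyclohex-2-en-1-one
Conditions: Dess–Martin periodinane, NaHCO3, CH2Cl2, 0 °C
Reagents that add atoms: none
Why: Oxidation of the allylic alcohol gives the enone; neutral conditions avoid elimination of silanol, which would lead on to a phenol.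

Step 8
Reactants: 10 (4R,5S)-5-[(tert-butyldiphenylsilyl)oxy]-4-methylcyclohex-2-en-1-one; 11 trimethyl(propa-1,2-dienyl)silane
Product: 12 cis-hydrindenone (target locants): C8 ketone; 6α-OTBDPS; 5α-CH3; C4a–C4H2–C3(SiMe3)=C1H–C8a
Conditions: TiCl4 (1.5 equiv), CH2Cl2, −78 °C; aqueous NaHCO3
Reagents that add atoms: none
Why: Danheiser [3+2] annulation: the terminal CH2 of the allene attacks C4a of the TiCl4-activated enone on the face opposite to both the pseudoaxial 4-methyl and the equatorial 5-silyloxy group (cis to each other, so axial attack is anti to both), the vinyl cation rearranges by 1,2-silyl shift and the titanium enolate closes the five-membered ring at C8a, which can only be cis-fused.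

Step 9
Reactants: 12 silylated cis-hydrindenone
Product: 13 cis-hydrindenone: C8 ketone; 6α-OTBDPS; 5α-CH3; C4a–C4H2–C3H=C1H–C8a
Conditions: TFA, CH2Cl2, 0 °C to rt
Reagents that add atoms: none
Why: Protodesilylation by ipso protonation of the vinylsilane (β-silyl cation) and loss of the silyl group leaves the alkene in place; the TBDPS ether tolerates the acid, and the cis-fused hydrindenone has no drive to epimerise.

Step 10
Reactants: 13 cis-hydrindenone
Product: 14 cis-hydrindene ketal: C8 1,3-dioxolane; 6α-OTBDPS; 5α-CH3; C1=C3 alkene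
Conditions: (TMSOCH2)2, TMSOTf (cat.), CH2Cl2, −78 to −20 °C; pyridine quench
Reagents that add atoms: 1,2-bis(trimethylsilyloxy)ethane, C[Si](C)(C)OCCO[Si](C)(C)C
Why: Noyori ketalisation under aprotic, cold conditions masks the ketone against the strong base of step 11 without moving the 3-ene, epimerising C8a or ionising the silyloxy group.

Step 11
Reactants: 14 cis-hydrindene ketal; 15 bromoform
Product: 17 cis-fused 2-bromo-octalin-3-ol: C1H=C2(Br)–C3H(OH); C8 dioxolane; 6α-OTBDPS; 5α-CH3; both C3 epimers, via dibromocyclopropane 16 (not isolated)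
Conditions: CHBr3, KOtBu, pentane, −10 to 0 °C; filter, concentrate below 25 °C; then AgClO4, CaCO3, acetone/H2O (4:1), rt, dark
Reagents that add atoms: water, O
Why: Dibromocarbene, formed from bromoform by loss of HBr, adds in a concerted [2+1] manner to the cyclopentene of 14 from its convex α face and forms C1–C2 and C2–C3; monovalent silver then removes the endo bromide while the cyclopropane opens in the disrotatory sense that the ring allows, which breaks C1–C3 and turns the five-membered ring into the six-membered 2-bromoallyl cation of ring A (a ring expansion by electrocyclic opening, not a cyclisation), and water captures this cation. This is the known gem-dibromocyclopropanation and silver-promoted ring opening of cyclopentenes to 2-bromocyclohex-2-enols; 16 is taken on crude because such bicyclo[3.1.0]hexanes drift thermally to the allylic dibromide, which silver ionises to the same cation. The step needs water to attack C3 and not C1: C1 is flanked by the fusion carbon C8a and the fully substituted ketal carbon and is deactivated inductively by the ketal oxygens, whereas C3 has only the C4 methylene beside it. The new carbinol centre has no reliable control element (capture on the open α face should favour the 3α-alcohol), so the route does not depend on it: C3 is oxidised in step 12 and set by hydride in step 14. CaCO3 takes up the perchloric acid that is released, which protects the dioxolane and the silyl ether. The cis ring fusion, C5 and C6 are not touched.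

Step 12
Reactants: 17 2-bromo-octalin-3-ol (C3 epimers)
Product: 18 2-bromo-enone: C3 ketone; C1H=C2(Br); C8 dioxolane; 6α-OTBDPS; 5α-CH3
Conditions: Dess–Martin periodinane, NaHCO3, CH2Cl2, 0 °C to rt
Reagents that add atoms: none
Why: Oxidation of the allylic alcohol merges both C3 epimers into one enone under conditions that do not enolise toward C8a.

Step 13
Reactants: 18 2-bromo-enone
Product: 19 2-methyl-enone: C3 ketone; C1H=C2(CH3); C8 dioxolane; 6α-OTBDPS; 5α-CH3
Conditions: MeZnCl (3 equiv), Pd(PPh3)4 (5 mol%), THF, 50 °C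
Reagents that add atoms: methylzinc chloride, C[Zn]Cl
Why: Negishi coupling (oxidative addition of zerovalent palladium into the activated C2–Br bond, transmetalation, reductive elimination) installs the C2 methyl without base, so H-8a is not epimerised.

Step 14
Reactants: 19 2-methyl-enone
Product: 20 3β-alcohol: C1H=C2(CH3)–C3H(OH); C8 dioxolane; 6α-OTBDPS; 5α-CH3
Conditions: NaBH4, CeCl3·7H2O, MeOH, −78 to −40 °C
Reagents that add atoms: none
Why: Luche 1,2-reduction delivers hydride to C3 from the α face (in one half-chair the β face is blocked by the axial C4a–C5 bond, in the other α attack is the preferred axial one), which sets the 3β-hydroxyl of the target.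

Step 15
Reactants: 20 3β-alcohol ketal
Product: 21 hydroxy ketone: C8 ketone; 3β-OH; 6α-OTBDPS; 5α-CH3; C1=C2(CH3)
Conditions: PPTS, acetone/H2O (10:1), 50 °C
Reagents that add atoms: water, O
Why: Mild acid hydrolysis of the dioxolane; PPTS is weak enough that the 1-ene should not move into conjugation with the C8 ketone and C8a should not epimerise, and the TBDPS ether is stable.

Step 16
Reactants: 21 hydroxy ketone
Product: 22 diol: C8(OH)(isopropenyl) (C8 configuration immaterial); 3β-OH; 6α-OTBDPS; 5α-CH3
Conditions: CH2=C(CH3)MgBr (4 equiv), CeCl3 (anhydrous, 4 equiv), THF, −78 °C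
Reagents that add atoms: isopropenylmagnesium bromide, CC(=C)[Mg]Br
Why: Organocerium 1,2-addition (Imamoto) is nucleophilic but weakly basic, so the doubly activated H-8a is not removed; one equivalent is consumed by the C3 hydroxyl, and the new C8 centre is erased in step 20.

Step 17
Reactants: 22 diol
Product: 23 3β-acetate: C8(OH)(isopropenyl); 6α-OTBDPS; 5α-CH3
Conditions: Ac2O, pyridine, DMAP (cat.), CH2Cl2, 0 °C
Reagents that add atoms: acetic anhydride, CC(=O)OC(C)=O
Why: The secondary allylic alcohol is acetylated while the hindered tertiary alcohol does not react under these conditions.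

Step 18
Reactants: 23 3β-acetate
Product: 24 6α-alcohol: 3β-OAc; C8(OH)(isopropenyl); 6α-OH; 5α-CH3
Conditions: TBAF, AcOH (1:1), THF, rt to 40 °C
Reagents that add atoms: none
Why: Fluoride cleaves the Si–O bond; buffering with acetic acid keeps the acetate and the tertiary allylic alcohol intact.

Step 19
Reactants: 24 6α-alcohol
Product: 25 3β,6β-diacetate: C8(OH)(isopropenyl); 5α-CH3
Conditions: AcOH, PPh3, DIAD, toluene, 0 °C to rt
Reagents that add atoms: acetic acid, CC(=O)O
Why: Mitsunobu esterification: acetate displaces the oxyphosphonium of the axial 6α-alcohol by SN2 from the open β side, which inverts C6 and gives the equatorial 6β-acetate of the target; the tertiary alcohol is inert.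

Step 20
Reactants: 25 3β,6β-diacetate tertiary alcohol
Product: 27 (E)-C10 alcohol: C8=C9(CH3)CH2OH with CH2OH on the C7 side; 3β,6β-diacetate, via C10 trimethylsilyl ether 26 (not isolated)
Conditions: Ph3SiOReO3 (5 mol%), BSA (1.5 equiv), Et2O, −50 to 0 °C; then aqueous citric acid, THF, 0 °C
Reagents that add atoms: none
Why: Rhenium-oxo-catalysed 1,3-transposition: the perrhenate ester of the tertiary alcohol undergoes a chair-like [3,3] shift to the primary ester, and BSA silylates only the unhindered primary alcohol, which pulls the otherwise unfavourable equilibrium over; with the more substituted C8a pseudo-equatorial in the chair the CH2O terminus ends on the C7 side (E), which is also the less strained isomer, although the preference is expected to be modest and separation from the Z isomer may be needed.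

Step 21
Reactants: 27 (E)-C10 alcohol
Product: 28 CNP0262962.1, (3R,4aS,5R,6R,8aS,8E) in the locants of the overview
Conditions: HCO2H, DCC, DMAP (cat.), CH2Cl2, 0 °C
Reagents that add atoms: formic acid, O=CO
Why: Carbodiimide (Steglich) esterification formylates the primary allylic alcohol under neutral conditions and as the last step, so the labile formate meets no further reagent.

**Compound list**

1 | 3-[(tert-butyldimethylsilyl)oxy]propanal | CC(C)(C)[Si](C)(C)OCCC=O | starting material
2 | (E)-but-2-ene | C/C=C/C | starting material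
3 | (E)-crotyldiisopinocampheylborane, from (+)-Ipc2BOMe | C/C=C/CB([C@H]1C[C@H]2C[C@@H]([C@@H]1C)C2(C)C)[C@H]1C[C@H]2C[C@@H]([C@@H]1C)C2(C)C | intermediate (not isolated)
4 | (3S,4R)-1-[(tert-butyldimethylsilyl)oxy]-4-methylhex-5-en-3-ol | C[C@H](C=C)[C@@H](O)CCO[Si](C)(C)C(C)(C)C | intermediate
5 | (3S,4R)-3-[(tert-butyldiphenylsilyl)oxy]-1-[(tert-butyldimethylsilyl)oxy]-4-methylhex-5-ene | C[C@H](C=C)[C@@H](O[Si](c1ccccc1)(c1ccccc1)C(C)(C)C)CCO[Si](C)(C)C(C)(C)C | intermediate
6 | (3S,4R)-3-[(tert-butyldiphenylsilyl)oxy]-4-methylhex-5-en-1-ol | C[C@H](C=C)[C@@H](O[Si](c1ccccc1)(c1ccccc1)C(C)(C)C)CCO | intermediate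
7 | (3S,4R)-3-[(tert-butyldiphenylsilyl)oxy]-4-methylhex-5-enal | C[C@H](C=C)[C@@H](O[Si](c1ccccc1)(c1ccccc1)C(C)(C)C)CC=O | intermediate
8 | (5S,6R)-5-[(tert-butyldiphenylsilyl)oxy]-6-methylocta-1,7-dien-3-ol, C3 epimers | C[C@H](C=C)[C@@H](O[Si](c1ccccc1)(c1ccccc1)C(C)(C)C)CC(O)C=C | intermediate
9 | (4R,5S)-5-[(tert-butyldiphenylsilyl)oxy]-4-methylcyclohex-2-en-1-ol, C1 epimers | C[C@H]1[C@@H](O[Si](c2ccccc2)(c2ccccc2)C(C)(C)C)CC(O)C=C1 | intermediate
10 | (4R,5S)-5-[(tert-butyldiphenylsilyl)oxy]-4-methylcyclohex-2-en-1-one | C[C@H]1[C@@H](O[Si](c2ccccc2)(c2ccccc2)C(C)(C)C)CC(=O)C=C1 | intermediate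
11 | trimethyl(propa-1,2-dienyl)silane | C=C=C[Si](C)(C)C | starting material
12 | cis-hydrindenone, C8 ketone, 6α-OTBDPS, 5α-methyl, C3-SiMe3, 1(3)-ene | C[C@H]1[C@@H](O[Si](c2ccccc2)(c2ccccc2)C(C)(C)C)CC(=O)[C@@H]2C=C([Si](C)(C)C)C[C@H]12 | intermediate
13 | cis-hydrindenone, C8 ketone, 6α-OTBDPS, 5α-methyl, 1(3)-ene | C[C@H]1[C@@H](O[Si](c2ccccc2)(c2ccccc2)C(C)(C)C)CC(=O)[C@@H]2C=CC[C@H]12 | intermediate
14 | cis-hydrindene, C8 1,3-dioxolane, 6α-OTBDPS, 5α-methyl, 1(3)-ene (key-step precursor) | C[C@H]1[C@@H](O[Si](c2ccccc2)(c2ccccc2)C(C)(C)C)CC2(OCCO2)[C@@H]3C=CC[C@H]13 | intermediate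
15 | bromoform | BrC(Br)Br | starting material
16 | dibromocyclopropane, CBr2 bridging C1 and C3 on the α face of 14 | C[C@H]1[C@@H](O[Si](c2ccccc2)(c2ccccc2)C(C)(C)C)CC2(OCCO2)[C@@H]3[C@@H]4[C@@H](C4(Br)Br)C[C@H]13 | intermediate (not isolated)
17 | cis-fused 2-bromo-octalin-3-ol, C8 dioxolane, 6α-OTBDPS, 5α-methyl, C3 epimers (key-step product) | OC1C[C@@H]2[C@@H](C)[C@@H](O[Si](c3ccccc3)(c3ccccc3)C(C)(C)C)CC3(OCCO3)[C@@H]2C=C1Br | intermediate
18 | 2-bromo-enone (C3 ketone), C8 dioxolane, 6α-OTBDPS, 5α-methyl | O=C1C[C@@H]2[C@@H](C)[C@@H](O[Si](c3ccccc3)(c3ccccc3)C(C)(C)C)CC3(OCCO3)[C@@H]2C=C1Br | intermediate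
19 | 2-methyl-enone (C3 ketone), C8 dioxolane, 6α-OTBDPS, 5α-methyl | O=C1C[C@@H]2[C@@H](C)[C@@H](O[Si](c3ccccc3)(c3ccccc3)C(C)(C)C)CC3(OCCO3)[C@@H]2C=C1C | intermediate
20 | 3β-alcohol, C8 dioxolane, 6α-OTBDPS, 5α-methyl | O[C@@H]1C[C@@H]2[C@@H](C)[C@@H](O[Si](c3ccccc3)(c3ccccc3)C(C)(C)C)CC3(OCCO3)[C@@H]2C=C1C | intermediate
21 | 3β-hydroxy C8 ketone, 6α-OTBDPS, 5α-methyl | O[C@@H]1C[C@@H]2[C@@H](C)[C@@H](O[Si](c3ccccc3)(c3ccccc3)C(C)(C)C)CC(=O)[C@@H]2C=C1C | intermediate
22 | 3β-hydroxy C8 isopropenyl carbinol (C8 epimers), 6α-OTBDPS | O[C@@H]1C[C@@H]2[C@@H](C)[C@@H](O[Si](c3ccccc3)(c3ccccc3)C(C)(C)C)CC(O)(C(C)=C)[C@@H]2C=C1C | intermediate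
23 | 3β-acetoxy C8 isopropenyl carbinol, 6α-OTBDPS | CC(=O)O[C@@H]1C[C@@H]2[C@@H](C)[C@@H](O[Si](c3ccccc3)(c3ccccc3)C(C)(C)C)CC(O)(C(C)=C)[C@@H]2C=C1C | intermediate
24 | 3β-acetoxy-6α-hydroxy C8 isopropenyl carbinol | CC(=O)O[C@@H]1C[C@@H]2[C@@H](C)[C@@H](O)CC(O)(C(C)=C)[C@@H]2C=C1C | intermediate
25 | 3β,6β-diacetoxy C8 isopropenyl carbinol | CC(=O)O[C@@H]1C[C@@H]2[C@@H](C)[C@H](OC(C)=O)CC(O)(C(C)=C)[C@@H]2C=C1C | intermediate
26 | (E)-C10 trimethylsilyl ether of 27 | CC(=O)O[C@@H]1C[C@@H]2[C@@H](C)[C@H](OC(C)=O)C/C(=C(/C)CO[Si](C)(C)C)[C@@H]2C=C1C | intermediate (not isolated)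
27 | (E)-C10 alcohol, 3β,6β-diacetate | CC(=O)O[C@@H]1C[C@@H]2[C@@H](C)[C@H](OC(C)=O)C/C(=C(/C)CO)[C@@H]2C=C1C | intermediate
28 | CNP0262962.1 | CC(=O)O[C@@H]1C[C@@H]2[C@@H](C)[C@H](OC(C)=O)C/C(=C(/C)COC=O)[C@@H]2C=C1C | target

**Step count**

Total: 21 steps. Longest linear sequence: 21 steps (1 to 28).

**Steps most likely to fail**

Step 20. The perrhenate ester of the crowded tertiary alcohol may ionise and lose a proton to give dienes, and the sigmatropic shift may discriminate poorly between the two geometries of the new C8=C9 bond. The fallback sets out from 25: PBr3 with catalytic pyridine in Et2O at −20 °C converts the tertiary allylic alcohol with allylic shift into the primary allylic bromide F1, whose geometric isomers can equilibrate through the allylic ion pair toward the less strained E form. Caesium formate in DMF then displaces bromide at the primary carbon and gives 28 directly, so the route is rejoined at 28 without passing through 27.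

Step 19. The oxyphosphonium ion of the axial, hindered 6α-alcohol may lose a proton from C5 or C7 and give ring B alkenes faster than acetate attacks, or the neighbouring tertiary hydroxyl may intercept it. The fallback sets out from 24: Dess–Martin oxidation gives the C6 ketone F2, and NaBH4 in MeOH at −40 °C delivers hydride axially from the α face to give the equatorial 6β-alcohol F3, trans to the equatorial 5α-methyl group. Acetylation of F3 with Ac2O, pyridine and DMAP returns to 25.

Step 8. The β-silyl vinyl cation formed after the conjugate addition may lose its silyl group before the titanium enolate closes the ring, which leaves a 3-propargyl ketone, or TiCl4 may promote loss of the silyloxy group. The fallback sets out from 10: allenyltributylstannane and TBSOTf in CH2Cl2 at −78 °C give the conjugate propargylation product, trapped as the tert-butyldimethylsilyl enol ether F4, with the same facial preference. Catalytic Ph3PAuCl/AgBF4 in CH2Cl2/MeOH then closes the five-membered ring by 5-endo-dig attack of the enol ether on the alkyne activated by monovalent gold and gives 13 directly, so the route is rejoined at 13 and step 9 is not needed.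

**Further compounds**

F1 | step 20 | (E)-C10 bromide, C8=C9(CH3)CH2Br, 3β,6β-diacetate | CC(=O)O[C@@H]1C[C@@H]2[C@@H](C)[C@H](OC(C)=O)C/C(=C(/C)CBr)[C@@H]2C=C1C
F2 | step 19 | C6 ketone, 3β-acetoxy C8 isopropenyl carbinol | CC(=O)O[C@@H]1C[C@@H]2[C@@H](C)C(=O)CC(O)(C(C)=C)[C@@H]2C=C1C
F3 | step 19 | 6β-alcohol, 3β-acetoxy C8 isopropenyl carbinol | CC(=O)O[C@@H]1C[C@@H]2[C@@H](C)[C@H](O)CC(O)(C(C)=C)[C@@H]2C=C1C
F4 | step 8 | tert-butyldimethylsilyl enol ether of the 3-propargyl ketone | C[C@H]1[C@@H](O[Si](c2ccccc2)(c2ccccc2)C(C)(C)C)CC(O[Si](C)(C)C(C)(C)C)=C[C@@H]1CC#C
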